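**Retrosynthetic overview**
1. Target 13 ⇒ isobutyrylation of epoxy alcohol 12, which comes from epoxy diol 10 by glycol cleavage and reduction (a CH(OH)CH2OH relay arm is cut back to CH2OH).
2. 10 ⇒ hydroxyl-directed epoxidation of allylic diol 9; the bought carbinol stereocentre sets the quaternary oxirane carbon and is destroyed afterwards.
3. 9 ⇒ methylenation, O-tigloylation and acetonide removal from o-hydroxyaryl ketone 5.
4. 5 ⇒ photochemical aryl–C bond formation (photo-Fries) in aryl ester 3, made from phenol 1 and L-glyceric acid acetonide 2.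
5. Ring order: arene and dioxolane are bought; the dioxolane is opened in step 4; the oxirane (step 5) is the only ring made.

Assumption: acid 2 (acetonide of L-glyceric acid, made commercially from L-serine or L-ascorbic acid) is bought as the free acid or freed from its commercial potassium salt or methyl ester just before use.

**Step 1**
Reactants: 1 4-methoxy-3-methylphenol; 2 (4S)-2,2-dimethyl-1,3-dioxolane-4-carboxylic acid
Product: 3 4-methoxy-3-methylphenyl (4S)-2,2-dimethyl-1,3-dioxolane-4-carboxylate
Conditions: DCC, DMAP (cat.), CH2Cl2, 0 °C → rt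
Reagents that add atoms: none
Why: Steglich esterification of a phenol is routine, and at 0 °C with only catalytic DMAP the bought α-alkoxy stereocentre is not epimerised.

**Step 2**
Reactants: 3 4-methoxy-3-methylphenyl (4S)-2,2-dimethyl-1,3-dioxolane-4-carboxylate
Product: 5 [(4S)-2,2-dimethyl-1,3-dioxolan-4-yl](2-hydroxy-5-methoxy-4-methylphenyl)methanone, via ortho-acyl cyclohexadienone 4 (not isolated)
Conditions: hν (254 nm, low-pressure Hg, FEP-tube flow reactor), degassed MeCN (0.02 M), rt
Reagents that add atoms: none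
Why: Proposed new method: a photo-Fries rearrangement in which the migrating acyl group is an α-stereogenic, acetal-protected 2,3-dioxygenated (glyceroyl) unit, a substrate class not yet put through this reaction; excitation of the aryl ester homolyses the ArO–C(O) bond to a caged singlet aryloxyl/acyl radical pair that recombines at the less hindered ortho carbon (para is blocked by OMe, the other ortho carbon is flanked by Me) to dienone 4, which tautomerises to ketone 5 (photostable through excited-state proton transfer), and because the σ-acyl radical never involves the α-C–H and in-cage recombination (about 10^10 s-1) outruns decarbonylation of an α-alkoxyacyl radical (about 10^5–10^6 s-1) the bought stereocentre is carried over intact; closest known reaction type: photo-Fries rearrangement of simple aryl alkanoates and benzoates.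

**Step 3**
Reactants: 5 [(4S)-2,2-dimethyl-1,3-dioxolan-4-yl](2-hydroxy-5-methoxy-4-methylphenyl)methanone
Product: 8 2-[1-[(4R)-2,2-dimethyl-1,3-dioxolan-4-yl]ethenyl]-4-methoxy-5-methylphenyl (E)-2-methylbut-2-enoate, via potassium ketophenolate 6 (not isolated), via potassium alkenylphenolate 7 (not isolated)
Conditions: KHMDS (1.0 equiv), THF, −78 °C; Ph3P=CH2 (1.5 equiv, from Ph3PCH3Br + KHMDS), −78 → 40 °C; then tigloyl chloride (2 equiv), 0 °C, dark
Reagents that add atoms: methyltriphenylphosphonium bromide C[P+](c1ccccc1)(c1ccccc1)c1ccccc1.[Br-] (the CH2); tigloyl chloride C/C=C(\C)C(=O)Cl (the tigloyl group); potassium bis(trimethylsilyl)amide C[Si](C)(C)[N-][Si](C)(C)C.[K+] (K+ of intermediates 6 and 7 only)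
Why: Wittig methylenation is run on phenolate 6, whose ortho-oxido group shuts down α-deprotonation so the bought stereocentre is untouched (S → R is a CIP priority change only), and phenolate 7 is O-acylated in the same flask (Schotten–Baumann-type acylation) so the phenol is masked before any benzylic C–O bond exists.

**Step 4**
Reactants: 8 2-[1-[(4R)-2,2-dimethyl-1,3-dioxolan-4-yl]ethenyl]-4-methoxy-5-methylphenyl (E)-2-methylbut-2-enoate
Product: 9 2-[(3R)-3,4-dihydroxybut-1-en-2-yl]-4-methoxy-5-methylphenyl (E)-2-methylbut-2-enoate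
Conditions: AcOH/H2O/THF (3:1:1), 40 °C
Reagents that add atoms: none
Why: Mild acid-catalysed acetonide hydrolysis frees the 1,2-diol that directs the epoxidation and is later cleaved, and leaves the aryl tiglate and the 1,1-disubstituted alkene untouched.

**Step 5**
Reactants: 9 2-[(3R)-3,4-dihydroxybut-1-en-2-yl]-4-methoxy-5-methylphenyl (E)-2-methylbut-2-enoate
Product: 10 2-[(2R)-2-[(1S)-1,2-dihydroxyethyl]oxiran-2-yl]-4-methoxy-5-methylphenyl (E)-2-methylbut-2-enoate
Conditions: VO(acac)2 (5 mol%), t-BuOOH (decane, 1.5 equiv), 2,6-lutidine (cat.), CH2Cl2, 0 °C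
Reagents that add atoms: tert-butyl hydroperoxide CC(C)(C)OO
Why: Hydroxyl-directed vanadium-catalysed epoxidation of a 2-substituted secondary allylic alcohol delivers oxygen through the transition state in which the carbinol H lies next to the aryl group (A(1,2) strain), giving the erythro epoxy alcohol, so the bought (3R)-carbinol sets the quaternary oxirane carbon as R while the electron-poor tiglate alkene does not react.

**Step 6**
Reactants: 10 2-[(2R)-2-[(1S)-1,2-dihydroxyethyl]oxiran-2-yl]-4-methoxy-5-methylphenyl (E)-2-methylbut-2-enoate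
Product: 12 2-[(2S)-2-(hydroxymethyl)oxiran-2-yl]-4-methoxy-5-methylphenyl (E)-2-methylbut-2-enoate, via epoxy aldehyde 11 (not isolated)
Conditions: NaIO4, THF/pH 7 phosphate buffer, 0 °C; extractive work-up; then NaBH4, CeCl3·7H2O, MeOH, −40 °C
Reagents that add atoms: none
Why: Malaprade glycol cleavage at pH 7 cuts the relay carbon off as formaldehyde, and the labile α-epoxy aldehyde 11 is reduced at once under Luche-type conditions that are cold and weakly basic enough to avoid tigloyl migration and epoxide opening; the quaternary centre is not touched (R in 11, S in 12 by CIP priority only).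

**Step 7**
Reactants: 12 2-[(2S)-2-(hydroxymethyl)oxiran-2-yl]-4-methoxy-5-methylphenyl (E)-2-methylbut-2-enoate
Product: 13 2-[(2R)-2-[(2-methylpropanoyloxy)methyl]oxiran-2-yl]-4-methoxy-5-methylphenyl (E)-2-methylbut-2-enoate (the target, CNP0256150.1)
Conditions: isobutyric anhydride, pyridine, DMAP (cat.), CH2Cl2, 0 °C
Reagents that add atoms: isobutyric anhydride CC(C)C(=O)OC(=O)C(C)C
Why: DMAP-catalysed acylation of the primary alcohol under buffered basic conditions leaves the epoxide and the aryl tiglate intact and gives the target (descriptor back to R by CIP priority).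

**Compound list**
1 | 4-methoxy-3-methylphenol | COc1ccc(O)cc1C | starting material
2 | (4S)-2,2-dimethyl-1,3-dioxolane-4-carboxylic acid | OC(=O)[C@@H]1COC(C)(C)O1 | starting material
3 | 4-methoxy-3-methylphenyl (4S)-2,2-dimethyl-1,3-dioxolane-4-carboxylate | COc1ccc(OC(=O)[C@@H]2COC(C)(C)O2)cc1C | intermediate
4 | 6-[(4S)-2,2-dimethyl-1,3-dioxolane-4-carbonyl]-4-methoxy-3-methylcyclohexa-2,4-dien-1-one (C6 epimers) | COC1=CC(C(=O)[C@@H]2COC(C)(C)O2)C(=O)C=C1C | intermediate
5 | [(4S)-2,2-dimethyl-1,3-dioxolan-4-yl](2-hydroxy-5-methoxy-4-methylphenyl)methanone | COc1cc(C(=O)[C@@H]2COC(C)(C)O2)c(O)cc1C | intermediate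
6 | potassium 2-[(4S)-2,2-dimethyl-1,3-dioxolane-4-carbonyl]-4-methoxy-5-methylphenolate | COc1cc(C(=O)[C@@H]2COC(C)(C)O2)c([O-])cc1C.[K+] | intermediate
7 | potassium 2-[1-[(4R)-2,2-dimethyl-1,3-dioxolan-4-yl]ethenyl]-4-methoxy-5-methylphenolate | COc1cc(C(=C)[C@@H]2COC(C)(C)O2)c([O-])cc1C.[K+] | intermediate
8 | 2-[1-[(4R)-2,2-dimethyl-1,3-dioxolan-4-yl]ethenyl]-4-methoxy-5-methylphenyl (E)-2-methylbut-2-enoate | C/C=C(\C)C(=O)Oc1cc(C)c(OC)cc1C(=C)[C@@H]1COC(C)(C)O1 | intermediate
9 | 2-[(3R)-3,4-dihydroxybut-1-en-2-yl]-4-methoxy-5-methylphenyl (E)-2-methylbut-2-enoate | C/C=C(\C)C(=O)Oc1cc(C)c(OC)cc1C(=C)[C@@H](O)CO | intermediate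
10 | 2-[(2R)-2-[(1S)-1,2-dihydroxyethyl]oxiran-2-yl]-4-methoxy-5-methylphenyl (E)-2-methylbut-2-enoate | C/C=C(\C)C(=O)Oc1cc(C)c(OC)cc1[C@]1([C@@H](O)CO)CO1 | intermediate
11 | 2-[(2R)-2-formyloxiran-2-yl]-4-methoxy-5-methylphenyl (E)-2-methylbut-2-enoate | C/C=C(\C)C(=O)Oc1cc(C)c(OC)cc1[C@]1(C=O)CO1 | intermediate
12 | 2-[(2S)-2-(hydroxymethyl)oxiran-2-yl]-4-methoxy-5-methylphenyl (E)-2-methylbut-2-enoate | C/C=C(\C)C(=O)Oc1cc(C)c(OC)cc1[C@]1(CO)CO1 | intermediate
13 | 2-[(2R)-2-[(2-methylpropanoyloxy)methyl]oxiran-2-yl]-4-methoxy-5-methylphenyl (E)-2-methylbut-2-enoate | C/C=C(\C)C(=O)Oc1cc(C)c(OC)cc1[C@]1(COC(=O)C(C)C)CO1 | target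

**Totals**
Total step count: 7. Longest linear sequence: 7 steps (1 → 13).

**Three steps most likely to fail**

(a) Step 2, the proposed new photo-Fries step. Likely problems are incomplete conversion (product 5 acts as an inner filter), some of the ortho isomer next to the methyl group, cage escape back to phenol 1, and erosion of the enantiomeric ratio if ketene-type fragmentation and re-addition occurs; the ratio of 5 should be checked by chiral HPLC. The fallback uses only known chemistry, sets out from 1 and 2 and comes back at 5. Phenol 1 is brominated with NBS in MeCN at 0 °C at the same ortho carbon to give 2-bromo-4-methoxy-5-methylphenol F1. Acid 2 is converted with MeNHOMe·HCl, EDC and N-methylmorpholine into the Weinreb amide (4S)-N-methoxy-N,2,2-trimethyl-1,3-dioxolane-4-carboxamide F2. F1 with n-BuLi (2.2 equiv, THF, −78 °C) gives lithium 2-lithio-4-methoxy-5-methylphenolate F3, which adds to F2 and, after NH4Cl work-up, gives ketone 5.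

(b) Step 3, Wittig methylenation of the deactivated, α-branched phenolate ketone. It may be sluggish, and prolonged heating with ylide could start to erode the α-stereocentre. The fallback sets out from 5 and comes back at 7. A non-basic Peterson sequence is used: Me3SiCH2MgCl/CeCl3 (THF, −78 → 0 °C) adds to the ketone without enolisation to give the β-hydroxysilane 2-[1-[(4S)-2,2-dimethyl-1,3-dioxolan-4-yl]-1-hydroxy-2-(trimethylsilyl)ethyl]-4-methoxy-5-methylphenol F4 (both carbinol epimers, which converge). KH in THF then effects elimination and gives potassium alkenylphenolate 7 directly, which is acylated with tigloyl chloride in the same flask as in the route.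

(c) Step 5, the directed epoxidation. The free 1,2-diol can chelate vanadium and lower rate or diastereoselectivity, and the tertiary benzylic epoxide can be opened by the Lewis-acidic catalyst. The fallback sets out from 9 and comes back at 10. It abandons the unprotected diol so that the substrate becomes the classical case of a single secondary allylic alcohol: the primary hydroxyl is silylated (TBSCl, imidazole, CH2Cl2, 0 °C) to 2-[(3R)-4-(tert-butyldimethylsilyloxy)-3-hydroxybut-1-en-2-yl]-4-methoxy-5-methylphenyl (E)-2-methylbut-2-enoate F5. VO(acac)2/t-BuOOH epoxidation gives 2-[(2R)-2-[(1S)-2-(tert-butyldimethylsilyloxy)-1-hydroxyethyl]oxiran-2-yl]-4-methoxy-5-methylphenyl (E)-2-methylbut-2-enoate F6, and buffered TBAF/AcOH in THF at 0 °C releases epoxy diol 10.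

**Further compounds**
F1 | step 2 | 2-bromo-4-methoxy-5-methylphenol | COc1cc(Br)c(O)cc1C
F2 | step 2 | (4S)-N-methoxy-N,2,2-trimethyl-1,3-dioxolane-4-carboxamide | CON(C)C(=O)[C@@H]1COC(C)(C)O1
F3 | step 2 | lithium 2-lithio-4-methoxy-5-methylphenolate | COc1cc([Li])c(O[Li])cc1C
F4 | step 3 | 2-[1-[(4S)-2,2-dimethyl-1,3-dioxolan-4-yl]-1-hydroxy-2-(trimethylsilyl)ethyl]-4-methoxy-5-methylphenol (both carbinol epimers) | COc1cc(C(O)(C[Si](C)(C)C)[C@@H]2COC(C)(C)O2)c(O)cc1C
F5 | step 5 | 2-[(3R)-4-(tert-butyldimethylsilyloxy)-3-hydroxybut-1-en-2-yl]-4-methoxy-5-methylphenyl (E)-2-methylbut-2-enoate | C/C=C(\C)C(=O)Oc1cc(C)c(OC)cc1C(=C)[C@@H](O)CO[Si](C)(C)C(C)(C)C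
F6 | step 5 | 2-[(2R)-2-[(1S)-2-(tert-butyldimethylsilyloxy)-1-hydroxyethyl]oxiran-2-yl]-4-methoxy-5-methylphenyl (E)-2-methylbut-2-enoate | C/C=C(\C)C(=O)Oc1cc(C)c(OC)cc1[C@]1([C@@H](O)CO[Si](C)(C)C(C)(C)C)CO1
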